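- Late in the simulated runs target climbs almost in a straight line, so a flask at 30 h can be reckoned from the last stretch of its neighbour, provided the partner already used is counted.

| flask | substrate | partner | free catalyst | second catalyst | remark | time |
|---|---|---|---|---|---|---|
| midnight | 0.020 M | 0.022 M (fed, over 3.0 h) | 0.093 mM | 19 µM | run made earlier; the fed solution adds 0.50 times the starting volume |  |
| spring | 0.020 M | 0.022 M (fed, over 3.0 h) | 0.27 mM | 19 µM | run made earlier; the fed solution adds 0.50 times the starting volume |  |
| summer | 0.020 M | 0.022 M (fed, over 3.0 h) | 0.52 mM | 19 µM | run made earlier; the fed solution adds 0.50 times the starting volume |  |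
| Tuesday's | 0.020 M | 0.0220 M (fed, over 3.0 h) | 0.40 mM | 19 µM | the fed solution adds 0.50 times the starting volume | 30 h |
| Saturday's | 0.020 M | 0.0220 M (fed, over 3.0 h) | 0.20 mM | 19 µM | the fed solution adds 0.50 times the starting volume | 30 h |
| Thursday's | 0.020 M | 0.0220 M (fed, over 3.0 h) | 0.12 mM | 19 µM | the fed solution adds 0.50 times the starting volume | 30 h |
| Friday's | 0.020 M | 0.0220 M (fed, over 3.0 h) | 0.60 mM | 19 µM | the fed solution adds 0.50 times the starting volume | 30 h |

| run | time / h | target / % |
|---|---|---|
| midnight | 3.00 | 0.7 |
| midnight | 6.00 | 2.5 |
| midnight | 10.0 | 5.4 |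
| midnight | 12.0 | 7.3 |
| midnight | 15.0 | 10.4 |
| spring | 1.33 | 1.0 |
| spring | 4.00 | 2.8 |
| spring | 8.00 | 7.3 |
| spring | 10.0 | 9.8 |
| spring | 15.0 | 15.2 |
| summer | 1.33 | 0 |
| summer | 4.00 | 3.9 |
| summer | 8.00 | 9.3 |
| summer | 10.0 | 12.0 |
| summer | 15.0 | 19.7 |

(standard deviation of a reading: 0.5 percentage points)

- every charge counts on the volume at the start, and the solution that is fed holds the whole dose
- the numbers in the tables scatter by 0.5 percentage points (one standard deviation)
- what may be going on: partner + catalyst intermediate -> second catalyst + target; substrate + partner -> uncatalysed product; second catalyst + open intermediate <-> catalyst intermediate; target -> over-reaction product; substrate + free catalyst -> free catalyst + open intermediate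

1. the flasks put in order of amount of target, in percent of the substrate charged, best first, at 30 h (Tuesday's / Saturday's / Thursday's / Friday's)
2. the amount of target, in percent of the substrate charged of the flask you put first, at 30 h
3. the amount of target, in percent of the substrate charged of the flask you put last, at 30 h

- Thursday's resembles the midnight run, with 0.12 mM of free catalyst against 0.093 mM. Between 10.0 h and 15.0 h, midnight gains 0.0100 h⁻¹ of the charged substrate and spring 0.0108 h⁻¹. Free catalyst rises 2.90-fold between these runs, far more than the slope's 1.08-fold, so midnight's slope can serve Thursday's, erring slightly low.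
- Partner meets catalyst intermediate in the step that makes target. With catalyst intermediate taken as steady, that step is pseudo-first-order in partner, and the slope follows the share of partner left. That share is one minus target times 0.909, the ratio of the two charges, and it averages 0.928 over midnight's stretch. Slope over share gives the partner pace 0.0108 h⁻¹.
- For Thursday's, the reckoning starts from midnight's 10.4% at 15.0 h, where the share is 0.905. Holding that share for 15.0 h gives 25.0%. That answer leaves a share of 0.772, so a second round on the mean share gives 24.0%.
- Friday's, at 0.60 mM, resembles summer, at 0.52 mM. Summer's pace is 0.0171 h⁻¹, faster than midnight's, and 0.821 of the partner stands at 15.0 h. The first round gives 40.8% and the second 38.3%. Readings at 15.0 h rise with free catalyst, so the reckoning ranks the flasks by loading.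
- The forecast gives Friday's > Tuesday's > Saturday's > Thursday's, with 40% and 27%, by “Extending the late slopes, trimmed slightly for partner loss and over-reaction”.
- The flasks give Friday's > Tuesday's > Saturday's > Thursday's, with Friday's at 38.7% against the reckoned 38.3%, and Thursday's at 24.9% against 24.0%.

    partner + catalyst intermediate → second catalyst + target (k = 1500 L mol⁻¹ h⁻¹)
    substrate + partner → uncatalysed product (k = 0.0450 L mol⁻¹ h⁻¹)
    second catalyst + open intermediate ⇌ catalyst intermediate (K = 730 L mol⁻¹, k = 2.40 × 10⁵ L mol⁻¹ h⁻¹)
    target → over-reaction product (k = 6.70 × 10⁻⁵ h⁻¹)
    substrate + free catalyst → free catalyst + open intermediate (k = 200 L mol⁻¹ h⁻¹)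

- Thursday's, read at 5.0 d, is the same flask with the time changed. From 24.9% at 30 h the share of partner is 0.774, and 90.0 h remain. Repeating the rounds with the pace until the answer stops moving gives 77.0%. The flask then holds 13.9% of substrate and 74.2% of target.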